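The synthesis rests on disconnecting the C7–C8 bond of the propane chain, between the carbinol carbon on the guaiacyl ring and the carbon that carries the syringyl ether oxygen. The feature exploited is the anti (erythro) C7–OH/C8–OAr pair flanked by the C9 hydroxymethyl group. C9 is read as a cleaved vinyl group, which reveals an (E)-γ-aryloxyallylboration retron. A 3-aryloxy-1-propenylboronate built on methyl syringate is isomerised by iridium to the (E)-γ-aryloxyallylboronate and added to vanillin acetate under (S)-TRIP catalysis. This one operation joins both aromatic halves and sets both stereocentres. Ozonolysis and global DIBAL-H reduction then deliver both CH2OH groups and the free phenol.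

Key step: step 2

Remark: C7, C8 and C9 denote the benzylic carbinol carbon, the aryloxy-bearing carbon and the CH2OH carbon of the chain, and the target is the (7R,8S) erythro (anti) isomer; the sense of induction of (S)-TRIP is assigned by analogy with allyl and crotyl pinacolboronates, and the enantiomeric catalyst would be used if the oxygenated reagent behaved oppositely.

Step 1
Reactants: 1 methyl syringate (methyl 4-hydroxy-3,5-dimethoxybenzoate); 2 (E)-3-chloroprop-1-enylboronic acid pinacol ester
Product: 3 methyl 3,5-dimethoxy-4-{[(E)-3-(4,4,5,5-tetramethyl-1,3,2-dioxaborolan-2-yl)prop-2-en-1-yl]oxy}benzoate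
Conditions: K2CO3, DMF, 50 °C
Reagents that add atoms: none
Why: Williamson ether synthesis, in which the phenoxide of 1 (acidified by the para ester) displaces the primary allylic chloride by SN2, while the vinyl-Bpin unit, its E geometry and the methyl ester should tolerate the mild carbonate base.

Step 2
Reactants: 3 the (E)-3-aryloxy-1-propenylboronate; 4 vanillin acetate (4-formyl-2-methoxyphenyl acetate)
Product: 7 methyl 4-{[(1R,2S)-1-(4-acetoxy-3-methoxyphenyl)-1-hydroxybut-3-en-2-yl]oxy}-3,5-dimethoxybenzoate, via allylboronate 5 (not isolated), via pinacol borate 6 (not isolated)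
Conditions: [Ir(cod)(PPh2Me)2]PF6 (3 mol %, activated with H2, then Ar purge), CH2Cl2, rt; then 4, (S)-TRIP [(S)-3,3'-bis(2,4,6-triisopropylphenyl)-1,1'-binaphthyl-2,2'-diyl hydrogen phosphate, 10 mol %], 4 Å MS, toluene, −30 °C; H2O work-up
Reagents that add atoms: none
Why: The H2-activated cationic iridium hydride moves the C=C bond of 3 by insertion/β-hydride elimination out of conjugation with boron and into conjugation with the aryloxy oxygen, which should give the (E)-enol ether 5, as is known for 3-alkoxy-1-propenylboronates and for allyl aryl ethers. Boronate 5 then adds to aldehyde 4 through its γ-carbon (C8) in a closed six-membered chair transition state (type I allylboration); the closest known reaction type is the chiral-phosphoric-acid-catalysed γ-alkoxyallylboration of aromatic aldehydes, which is also known in tandem with iridium-catalysed isomerisation of 1-alkenylboronates. No ring is closed in the product, and borate 6 is hydrolysed to 7 on work-up. The relative configuration (anti C7–OH/C8–OAr) follows from the E geometry of 5, which places both the aryloxy group and the aldehyde aryl group equatorial in the chair. The absolute configuration is set by the catalyst: (R)-TRIP, hydrogen-bonded to a boronate oxygen and to the formyl C–H, directs allyl and crotyl pinacolboronates to the Re face of ArCHO, so (S)-TRIP should give Si-face attack, hence 7R (the descriptor is R here because C8 bears oxygen) and, through the chair, 8S. The step needs a single aldehyde partner and a negligible uncatalysed background, which are secured by keeping the syringyl C1 substituent at the ester level, by the low intrinsic reactivity of γ-oxygenated pinacol allylboronates at −30 °C and by the more electrophilic acetate-protected aldehyde.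

Step 3
Reactants: 7 the (1R,2S)-homoallylic alcohol
Product: 10 (1R,2S)-1-(4-hydroxy-3-methoxyphenyl)-2-[4-(hydroxymethyl)-2,6-dimethoxyphenoxy]propane-1,3-diol, via secondary ozonide 8 (not isolated), via hydroxy aldehyde 9 (not isolated)
Conditions: O3, CH2Cl2, −78 °C (Sudan Red 7B end point); PPh3, −78 → 0 °C; then DIBAL-H (12 equiv), −78 → 0 °C; aq. Rochelle salt (near-neutral work-up)
Reagents that add atoms: ozone, [O-][O+]=O
Why: Criegee ozonolysis of the only alkene (both arenes are deactivated, one by the ester and one by the acetate) gives ozonide 8, PPh3 reduces it to aldehyde 9, and excess DIBAL-H in the same solvent reduces the aldehyde and the methyl ester to CH2OH groups and cleaves the aryl acetate, without breaking any bond at C7 or C8, so both stereocentres should be retained.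

Compound list
1 | methyl syringate (methyl 4-hydroxy-3,5-dimethoxybenzoate) | COC(=O)c1cc(OC)c(O)c(OC)c1 | starting material
2 | (E)-3-chloroprop-1-enylboronic acid pinacol ester | ClC/C=C/B1OC(C)(C)C(C)(C)O1 | starting material
3 | methyl 3,5-dimethoxy-4-{[(E)-3-(4,4,5,5-tetramethyl-1,3,2-dioxaborolan-2-yl)prop-2-en-1-yl]oxy}benzoate | COC(=O)c1cc(OC)c(OC/C=C/B2OC(C)(C)C(C)(C)O2)c(OC)c1 | intermediate
4 | vanillin acetate (4-formyl-2-methoxyphenyl acetate) | COc1cc(C=O)ccc1OC(C)=O | starting material
5 | methyl 3,5-dimethoxy-4-{[(E)-3-(4,4,5,5-tetramethyl-1,3,2-dioxaborolan-2-yl)prop-1-en-1-yl]oxy}benzoate (not isolated) | COC(=O)c1cc(OC)c(O/C=C/CB2OC(C)(C)C(C)(C)O2)c(OC)c1 | intermediate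
6 | O-(pinacolatoboryl) derivative of 7, (1R,2S) (not isolated) | COc1cc([C@@H](OB3OC(C)(C)C(C)(C)O3)[C@H](C=C)Oc2c(OC)cc(C(=O)OC)cc2OC)ccc1OC(C)=O | intermediate
7 | methyl 4-{[(1R,2S)-1-(4-acetoxy-3-methoxyphenyl)-1-hydroxybut-3-en-2-yl]oxy}-3,5-dimethoxybenzoate | COc1cc([C@@H](O)[C@H](C=C)Oc2c(OC)cc(C(=O)OC)cc2OC)ccc1OC(C)=O | intermediate
8 | secondary ozonide of 7 (1,2,4-trioxolan-3-yl in place of vinyl, C7 and C8 geometry unchanged, mixture at the trioxolane carbon; not isolated) | COc1cc([C@@H](O)[C@H](C3OCOO3)Oc2c(OC)cc(C(=O)OC)cc2OC)ccc1OC(C)=O | intermediate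
9 | methyl 4-{[(1R,2R)-1-(4-acetoxy-3-methoxyphenyl)-1-hydroxy-3-oxopropan-2-yl]oxy}-3,5-dimethoxybenzoate (same geometry as 7, the C8 descriptor changes by priority only; not isolated) | COc1cc([C@@H](O)[C@H](C=O)Oc2c(OC)cc(C(=O)OC)cc2OC)ccc1OC(C)=O | intermediate
10 | (1R,2S)-1-(4-hydroxy-3-methoxyphenyl)-2-[4-(hydroxymethyl)-2,6-dimethoxyphenoxy]propane-1,3-diol | COc1cc([C@@H](O)[C@H](CO)Oc2c(OC)cc(CO)cc2OC)ccc1O | target

Total step count: 3. Longest linear sequence: 3 (1 → 3 → 7 → 10).

Steps most likely to fail

Step 2:
- The double-bond migration may stop short or give an E/Z mixture, which would erode the anti selectivity.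
- The iridium hydride may walk on into the vinyl group of the product and destroy C8.
- The enol ether may decompose under the acid catalyst.
- The bulky 2,6-dimethoxyaryloxy group may lower the facial selectivity.

The fallback forms the same C7–C8 bond by an auxiliary-controlled aldol reaction. It sets out from 1 and 4 and comes back to the route at 10. Phenol 1 is alkylated with commercial (R)-4-benzyl-3-(chloroacetyl)oxazolidin-2-one (K2CO3, acetone, rt) to give the N-(aryloxyacetyl)oxazolidinone F1. Enolisation with Bu2BOTf/i-Pr2NEt (CH2Cl2, −78 °C) and addition to 4 (Evans syn aldol) should give the syn adduct F2, in which C8 has the required geometry and C7 is epimeric. Mitsunobu inversion at C7 with benzoic acid (PPh3, DIAD, THF, 0 °C) gives the anti benzoate F3. LiAlH4 (THF, 0 °C) then removes the auxiliary, the benzoate and the acetate and reduces the methyl ester, giving 10.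

Step 3:
- Ozone may attack the methoxylated rings.
- The unpurified α-aryloxy-β-hydroxy aldehyde may epimerise at C8 or undergo retro-aldol cleavage during the warm-up.
- The aluminium phenoxide may ionise the benzylic C7–O bond.

The fallback avoids ozone and separates the reductions. It sets out from 7, passes through 9 and comes back at 10. Lemieux–Johnson cleavage (OsO4 cat., NaIO4, 2,6-lutidine, dioxane/H2O) gives 9. This is captured at once with NaBH4 in MeOH at 0 °C and then treated with catalytic K2CO3 to complete methanolysis of the acetate, which gives the phenolic diol ester F4. F4 is purified and reduced separately with LiAlH4 (THF, 0 °C, Rochelle salt work-up) to 10.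

Step 1:
- The phenoxide may bind to boron, which would lead to protodeboronation.
- Displacement may occur in the SN2' sense.

The fallback installs boron after the ether bond. It sets out from 1 and comes back at 3. Phenol 1 is alkylated with propargyl bromide (K2CO3, DMF, rt) to give the propargyl ether F5. Hydroboration of the terminal alkyne with pinacolborane (dicyclohexylborane cat., neat, rt; syn addition, boron at the terminal carbon) gives 3.

Further compounds
F1 | step 2 | methyl 4-{2-[(4R)-4-benzyl-2-oxo-1,3-oxazolidin-3-yl]-2-oxoethoxy}-3,5-dimethoxybenzoate | COC(=O)c1cc(OC)c(OCC(=O)N2[C@H](Cc3ccccc3)COC2=O)c(OC)c1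
F2 | step 2 | methyl 4-{[(1S,2R)-1-(4-acetoxy-3-methoxyphenyl)-3-[(4R)-4-benzyl-2-oxo-1,3-oxazolidin-3-yl]-1-hydroxy-3-oxopropan-2-yl]oxy}-3,5-dimethoxybenzoate | COc1cc([C@H](O)[C@H](C(=O)N3[C@H](Cc4ccccc4)COC3=O)Oc2c(OC)cc(C(=O)OC)cc2OC)ccc1OC(C)=O
F3 | step 2 | methyl 4-{[(1R,2R)-1-(4-acetoxy-3-methoxyphenyl)-1-(benzoyloxy)-3-[(4R)-4-benzyl-2-oxo-1,3-oxazolidin-3-yl]-3-oxopropan-2-yl]oxy}-3,5-dimethoxybenzoate | COc1cc([C@@H](OC(=O)c5ccccc5)[C@H](C(=O)N3[C@H](Cc4ccccc4)COC3=O)Oc2c(OC)cc(C(=O)OC)cc2OC)ccc1OC(C)=O
F4 | step 3 | methyl 4-{[(1R,2S)-1,3-dihydroxy-1-(4-hydroxy-3-methoxyphenyl)propan-2-yl]oxy}-3,5-dimethoxybenzoate | COc1cc([C@@H](O)[C@H](CO)Oc2c(OC)cc(C(=O)OC)cc2OC)ccc1O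
F5 | step 1 | methyl 3,5-dimethoxy-4-(prop-2-yn-1-yloxy)benzoate | COC(=O)c1cc(OC)c(OCC#C)c(OC)c1
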